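(Readings and results are simulated for substances that don't exist.)

4 questions stand on two flasks, cedar and elm: which species holds most of the starting complex at the end, and how much.

| flask | starting complex | incoming ligand | remark | time |
|---|---|---|---|---|
| Wednesday's | 0.075 M | 1.3 equiv | run made earlier |  |
| cedar | 0.050 M | 1.30 equiv |  | 25 min |
| elm | 0.050 M | 3.90 equiv |  | 25 min |

Wednesday's run (percent of the starting complex charged)

| time / min | complex with two exchanged / % | complex with one exchanged / % | starting complex / % | complex with four exchanged / % | complex with three exchanged / % | isomer of the product / % |
|---|---|---|---|---|---|---|
| 0.667 | 4.0 | 35.1 | 59.5 | 1.0 | 1.5 | 0.3 |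
| 1.33 | 9.1 | 45.1 | 42.1 | 0 | 3.0 | 0 |
| 2.50 | 13.3 | 48.9 | 30.0 | 0.8 | 5.7 | 2.8 |
| 5.00 | 12.5 | 49.4 | 22.2 | 3.1 | 8.3 | 5.6 |
| 8.00 | 10.7 | 47.3 | 19.9 | 3.9 | 9.4 | 9.1 |

(scatter of a reading: 0.5 percentage points)

- the analysis behind the earlier runs scatters by 0.5 percentage points, standard deviation
- no earlier run changes the charge of incoming ligand; that part of a forecast is a guess

1. which of these there is most of at the end, counted by the starting complex in it, cedar (isomer of the product / complex with three exchanged / complex with four exchanged / complex with one exchanged / starting complex)
2. which of these there is most of at the end, counted by the starting complex in it, elm (isomer of the product / complex with three exchanged / complex with four exchanged / complex with one exchanged / starting complex)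
3. the largest of these amounts at the end, in percent of the starting complex charged, cedar
4. the largest of these amounts at the end, in percent of the starting complex charged, elm

Wednesday's run slows: its starting complex falls by 7.8 percentage points between the third and fourth readings, but by 2.3 points between the last two, with 19.9 % still standing. Each exchange should take one incoming ligand, so the charge caps the exchanges. Summing each complex's share times its exchanges at the last reading gives 1.22 with the isomer counted as one exchange. But with the isomer counted as two, the exchange count, the mean number of exchanges per starting complex charged, reads 1.31, which meets the charge of 1.3 equiv. So my reckoning takes the isomer as two-exchanged and incoming ligand as the limiting reagent.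

Cedar has the same equivalents, 1.30 equiv, but c(starting complex) is 0.050 M against 0.075 M. If the exchange steps are second order, dilution stretches their clock and leaves their path. Wednesday's last reading then falls at 12.0 min in cedar, earlier than 25 min. With the isomer counted as two, complex with one exchanged needs a further incoming ligand to become it, and the count at that reading already meets the charge, so I expect that complex to hold near 47.3 % in cedar. Elm's cap of 3.90 equiv allows complex with four exchanged at most 97.5 %, and I expect it to lead in elm.

The forecast names the same species for cedar, complex with one exchanged, but puts it at 36 %, lower than my reckoning, because “the one-exchanged complex slowly drains to isomer”, and it gives complex with four exchanged at 85 % for elm.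

Cedar ends with complex with one exchanged at 47.8 %, and elm with complex with four exchanged at 79.9 %.

    starting complex + incoming ligand → leaving ligand + complex with one exchanged (k = 10.0 /M/min)
    complex with one exchanged + incoming ligand → leaving ligand + complex with two exchanged (k = 5.30 /M/min)
    complex with two exchanged + incoming ligand → leaving ligand + complex with three exchanged (k = 10.0 /M/min)
    complex with three exchanged + incoming ligand → leaving ligand + complex with four exchanged (k = 6.60 /M/min)
    complex with two exchanged ⇌ isomer of the product (K = 10.0, k = 0.110 /min)
    crystals ⇌ leaving ligand, rate k6*(cs6 - [leaving ligand]) while solid is left; crystals form when [leaving ligand] > cs6 (solubility = 19.0 mM, k = 4.30 /min)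

Cedar keeps 0.044 % of its incoming ligand at 25.0 min. Its exchange count there is 1.30 against the charge of 1.30 equiv. In the neighbour flask, cedar with 2.20 equiv of incoming ligand, the count at the end is 2.19, and complex with one exchanged stands at 30.1 %.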